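(Readings and results were computed on assumed constants; noise was put on by code.)

The vessel is closed and stirred, and we ask how much product stands in it after the set time when we change the charge of free catalyst and leave the other charges as they are.

| flask | substrate | coupling partner | free catalyst | remark | time |
|---|---|---|---|---|---|
| larch | 1 M | 0.70 M | 140 mM | run made earlier |  |
| eta | 1.0 M | 0.700 M | 100 mM |  | 20 min |
| beta | 1.0 M | 0.700 M | 300 mM |  | 20 min |
| zeta | 1.0 M | 0.700 M | 1000 mM |  | 20 min |
| theta | 1.0 M | 0.700 M | 2500 mM |  | 20 min |

larch run (percent of the substrate charged)

| time / min | product / % | substrate / % |
|---|---|---|
| 3.00 | 31.3 | 57.2 |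
| 6.00 | 42.7 | 43.7 |
| 10.0 | 49.7 | 37.0 |
| 12.0 | 51.7 | 35.5 |
| 15.0 | 52.7 | 32.5 |
| 20.0 | 55.9 | 29.2 |

(scatter of a reading: 1 percentage point)

- the numbers in the tables scatter by 1 percentage point (one standard deviation)
- "hardly changes" means that all values lie within two and a half points (for a concentration: within two and a half percent of the largest)
- no earlier run changes the charge of free catalyst; that part of a forecast is a guess

- amount of product at the end, in percent of the substrate charged for eta, beta, zeta, theta, in this order
- the shape of the row from first to last (falls all the way / falls, then rises / rises, then falls / hardly changes / rises all the way)

1. We begin by counting turnovers. The larch run gives 3.99 when its product at 20.0 min is divided by its catalyst charge. We call this count of product made per catalyst charged the turnovers, the usual turnover number.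

2. A bench rule says that a catalyst gives the same turnovers whatever its charge, with the other charges held, so product is turnovers times catalyst. For the eta flask this gives 39.9 % of the substrate charged.

3. For the beta flask the same rule gives 120 %, which cannot be, because it is more than the whole substrate charge. If each product takes one coupling partner, the partner is the limiting reagent, and its ceiling is 70.0 %.

4. The border of the rule is found from the ratio of partner charge to catalyst charge, which is the number of turnovers the partner allows. In the eta flask that ratio is 7.00, more than the larch count, so the rule can still stand. In the beta flask it is 2.33, less than the larch count, so the rule has stopped working.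

5. Our own reckoning is therefore 39.9 % for eta, then a level top at the ceiling for beta, zeta and theta. No earlier run changes the catalyst charge, so this remains a guess.

6. The forecast, which differs from our reckoning both at eta and at the level top, gives 52 %, 62 %, 55 % and 35 %, a row that rises, then falls, in its words: “Free substrate then vanishes, so I expect the measured product to drop.”

The flasks give 52.9 %, 61.7 %, 50.1 % and 42.7 %, a row that rises, then falls.

    substrate + free catalyst ⇌ catalyst intermediate A (K = 0.950 M⁻¹, k = 0.270 M⁻¹ s⁻¹)
    catalyst intermediate C → free catalyst + product (k = 0.200 s⁻¹)
    catalyst intermediate A → catalyst intermediate B (k = 0.0990 s⁻¹)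
    coupling partner + catalyst intermediate B ⇌ catalyst intermediate C (K = 15.0 M⁻¹, k = 0.390 M⁻¹ s⁻¹)
    2 catalyst intermediate B → spent catalyst (k = 2.30 M⁻¹ s⁻¹)

In turnovers, the eta flask stands at 5.29, above the larch count, and the theta flask at 0.171, less than the 0.280 its partner allows. Taking away the step in which two catalyst intermediate B become spent catalyst lifts the theta flask from 42.7 % to 70.0 %, which is the 0.280 turnovers its partner allows. In the eta flask the same step is one part of what holds the product down: its removal lifts that flask from 52.9 % to 70.0 %, which is 7.00 turnovers.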